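What should I do to the epsilon flask at 80 min, and what is each option worth? These were the runs and the choices:

common to all: substrate 0.44 M; free catalyst 0.5 mol%; second catalyst 0.5 mol%

| flask | reagent | temperature | remark | time |
|---|---|---|---|---|
| epsilon | 0.80 equiv | 110 °C | the very flask that is asked about, followed so far |  |
| alpha | 0.80 equiv | 116 °C | run made earlier |  |
| flask | 0.800 equiv | 110 °C |  | 80 min |

| run | time / min | product / % | substrate / % |
|---|---|---|---|
| epsilon | 10.0 | 37.1 | 27.6 |
| epsilon | 20.0 | 50.9 | 21.7 |
| epsilon | 30.0 | 56.4 | 20.8 |
| epsilon | 40.0 | 58.4 | 20.5 |
| epsilon | 50.0 | 58.8 | 21.0 |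
| epsilon | 60.0 | 59.8 | 20.7 |
| alpha | 10.0 | 40.4 | 27.1 |
| alpha | 20.0 | 52.5 | 22.3 |
| alpha | 30.0 | 56.0 | 23.2 |
| alpha | 40.0 | 56.7 | 22.4 |
| alpha | 50.0 | 56.7 | 22.1 |
| alpha | 60.0 | 57.0 | 22.6 |

(each reading ± 0.5 percentage points)

- violet: at 80 min add reagent, 50.0% of the amount charged, then wait 25 min
- green: at 80 min add free catalyst, 100% of the amount charged, then wait 25 min
- teal: at 80 min take out 90% of the product then present, then wait 25 min
- red: at 80 min raise the temperature by 20 K, then wait 25 min
- blue: change nothing and wait 25 min more

- removed product is counted in
- what was read earlier has a scatter of 0.5 percentage points, one standard deviation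
- what may be going on: reagent + catalyst intermediate -> second catalyst + product; second catalyst + open intermediate <-> catalyst intermediate; substrate <-> dormant form; free catalyst + product -> spent catalyst; substrate + free catalyst <-> free catalyst + open intermediate
- "the catalyst" is free catalyst with its forms; second catalyst is a second catalyst
- additions bring no volume worth counting

- product, in percent of the substrate first charged, at 80 min
- the option that brings most further product ("none" if no option brings more than 2 percentage points) (violet / green / teal / red / blue / none)
- product present, with what was taken out counted in, in percent of the substrate first charged, after violet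
- product present, with what was taken out counted in, in percent of the substrate first charged, after blue

I followed one substrate molecule through its forks: in epsilon it could end as product, stay as substrate, or sit in neither reading. At the last reading, 60.0 min, I reckoned:

idle ratio = (whole charge − c(product) − c(substrate)) / c(substrate) = 19.5% / 20.7% = 0.942

I called this reading the idle ratio: the unread share of the charge per unit of substrate left. The hotter alpha run gave 0.903, so I took the unread share to be mostly dormant form standing beside substrate. That made the unused pool larger than the substrate reading:

unused pool = c(substrate) × (1 + idle ratio) = 40.2%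

Reagent was charged at 0.80 equiv, against product of 59.8%, so reagent was not acting as the limiting reagent, and violet added something not short. I committed to about 59.8% at 80 min, and to the same after violet or blue. Alpha, hotter from the start, stalled lower, at 57.0%, which gave me no ground to expect much from red, and teal renews neither pool nor reagent. With substrate and reagent both present, the catalysts were my suspects, and green renews one of them.

The forecast gave 59.7% now, 59.9% after violet, 59.8% after blue and green as best, holding that “fresh free catalyst restarts the opening”.

    reagent + catalyst intermediate → second catalyst + product (k = 13.0 M⁻¹ s⁻¹, Ea = 70.0 kJ mol⁻¹)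
    second catalyst + open intermediate ⇌ catalyst intermediate (K = 0.780 M⁻¹, k = 23.0 M⁻¹ s⁻¹, Ea = 67.0 kJ mol⁻¹, ΔH = −33.0 kJ mol⁻¹)
    substrate ⇌ dormant form (K = 0.900, k = 0.00410 s⁻¹, Ea = 120 kJ mol⁻¹, ΔH = −2.00 kJ mol⁻¹)
    free catalyst + product → spent catalyst (k = 0.0200 M⁻¹ s⁻¹, Ea = 82.0 kJ mol⁻¹)
    substrate + free catalyst ⇌ free catalyst + open intermediate (K = 0.340, k = 31.0 M⁻¹ s⁻¹, Ea = 69.0 kJ mol⁻¹, ΔH = −4.00 kJ mol⁻¹)
    (constants at 110 °C)

The epsilon flask gives 59.6% at 80 min, 59.6% after violet and 59.6% after blue, and green is best, with 8.3 percentage points more product. At 80.0 min free catalyst stands at 0% of its charge and spent catalyst at 100%. With substrate at 21.0%, the idle ratio gives a pool of 40.8% and so product of 59.2%.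

In the flask with 1.1 M of substrate, at the same equivalents and loadings, substrate stands at 16.3% at 80 min, and the idle ratio gives product of 68.3%. The computed value there is 68.4%.

The readings were generated by integration on assumed constants, noise included.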